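238 monomer units per chain is the number we carry through these flasks: the chain floor, free monomer charged divided by initiator charged. It is the average length at the far end, with the charged monomer in chains and one chain per charged initiator, if each initiator gives two radicals that end joined.

common to all: free monomer 20 mM

| run | initiator | remark | time |
|---|---|---|---|
| grey | 130 µM | run made earlier |  |
| alder | 84 µM |  | 30 h |
| ash | 84 µM |  | 60 h |

grey run (percent of the free monomer charged)

| time / h | monomer in chains / % | free monomer / % |
|---|---|---|
| 0.250 | 2.2 | 97.1 |
| 0.500 | 4.5 | 94.4 |
| 1.33 | 13.8 | 87.6 |
| 3.00 | 26.6 | 72.4 |

(readings scatter by 0.5 percentage points)

- the average divides the monomer in chains by the number of chains, living and dead together; two radicals that join make one chain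
- the analysis behind the earlier runs scatters by 0.5 percentage points, standard deviation
- the earlier runs do not show the number of chains; that part of a forecast is a guess
- no earlier run changes the charge of initiator; that part of a forecast is a guess

1. which of the two ends with the longer chains by the average number of monomer units in a chain (living and dead chains, two that joined counted as one) ("neither" if they lie within 10%) (alder / ash / neither)
2. average number of monomer units in a chain (living and dead chains, two that joined counted as one) at the end, alder
3. average number of monomer units in a chain (living and dead chains, two that joined counted as one) at the end, ash

We read a ladder of time scales from the grey run. On the fastest rung we put the radicals, which the readings do not show; we take them as a small steady stock handing monomer along. Next comes free monomer. Grey's 72.4% at 3.00 h gives a pseudo-first-order constant of 0.108 h⁻¹. If rate goes as the square root of initiator, which is a guess because no earlier run changes that charge, alder and ash run at 0.0865 h⁻¹, a lifetime of 11.6 h. Alder's 30 h is then 2.59 lifetimes and ash's 60 h is 5.17. On the slowest rung we put initiator, since grey shows no slowing over its 3.00 h; its life is unread.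

Now we join the two ends. Early on, few chains share the monomer, so they are long; at the far end stands the floor. Between them, length is the floor times the fraction of monomer reacted over the fraction of initiator that has reacted. Our constant leaves 7.46% of the free monomer at alder's end, so ash's extra time can add about that share to the chains while initiator goes on starting new ones. We therefore expect length to fall from alder to ash, with both above the floor.

The forecast names alder, with 450 (200 to 1000) for alder and 350 (180 to 750) for ash. In its words: “New chains keep forming after the monomer is nearly gone, so the average falls”.

The flask gives 444 for alder and 321 for ash, so alder ends longer.

    initiator → 2 initiating radical (k = 6.00 × 10⁻⁶ s⁻¹)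
    free monomer + initiating radical → growing radical + monomer in chains (k = 27700 L mol⁻¹ s⁻¹)
    free monomer + growing radical → monomer in chains + growing radical, rate k3*[growing radical]*[free monomer] (k = 1060 L mol⁻¹ s⁻¹)
    2 growing radical → dead chain (k = 1.00 × 10⁶ L mol⁻¹ s⁻¹)

The longer time is the main reason for the gap: ash stands at 321 after 60 h, against 444 for the same charges at 30 h. Alder has 89.0% of its monomer in chains and 52% of its initiator left, so the floor gives 441; ash, with 97.9% in chains and 27% of its initiator left, gives 319. The flask also holds growing radical, but in alder that is 0.0405% of the dead chain count. The neighbour, alder with 8.0 mM of free monomer, has 89.2% in chains and 52% of initiator left. Its floor of 95.2 gives 177, and the flask gives 178.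

The earlier runs and the new flask were generated by integration on assumed constants; noise was put on by code.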